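**Plan**
Numbering: furanone ring O1, C2 (C=O), C3 (side chain), C4 (Br), C5; exocyclic C6 (CBr2); carbinol carbon C1′. Retrosynthetic cuts, in order: acetyl–O at C1′; C5=C6; O1–C5 (the C3=C4 π bond folds back into a C3–C5 σ bond); C3–C4 and C4–C5 of the resulting cyclopropane; C3–C1′.
Enabling feature: the run C3=C4(Br)–C5–O1 of the furanone ring, bridged by the C2 carbonyl, is what a 2,2-dibromocyclopropane-1-carboxylic acid becomes after losing one bromide and opening. The CBr2 carbon maps onto C4 and arrives with its bromine, the ring CH2 maps onto C5, and the quaternary ring carbon maps onto C3.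
Forward order: butanal and an activated acrylate are joined (C3–C1′). CBr2 from bromoform is added across the acrylate C=CH2. The only ring of the target is closed by silver-induced opening of the cyclopropane acid. C6 is then brought in from CBr4 at C5 through the 2-silyloxyfuran.
Stereochemistry: the single stereocentre C1′ (R) comes from a β-isocupreidine-catalysed asymmetric Morita–Baylis–Hillman reaction, and its C–O bond is never broken afterwards. The cyclopropane centre forms as a mixture and disappears when C3 becomes sp2.
Protecting group: C1′–O travels as a TIPS ether and is acetylated last. An acetate would be displaced (SN2′) or hydrolysed in the basic cyclopropanation, and it would be expelled from the electron-rich 2-silyloxyfuran or from the dienolate of the endgame.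

Key step: step 6

Assumption: butanal is taken to follow the (R) sense of induction that this catalyst shows with other unbranched aliphatic aldehydes; the catalyst and all starting materials are commercial.

**Step 1**
Reactants: 1 butanal; 2 1,1,1,3,3,3-hexafluoropropan-2-yl acrylate
Product: 3 1,1,1,3,3,3-hexafluoropropan-2-yl (3R)-3-hydroxy-2-methylidenehexanoate
Conditions: β-isocupreidine (10 mol %), DMF, −55 °C
Reagents that add atoms: none
Why: The β-isocupreidine-catalysed asymmetric Morita–Baylis–Hillman reaction of this activated acrylate is established for unbranched aliphatic aldehydes, and the phenolic OH of the catalyst steers proton transfer in the betaine so that the ester released should carry the (R)-carbinol while the mismatched betaine is drained off as a dioxanone.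

**Step 2**
Reactants: 3 1,1,1,3,3,3-hexafluoropropan-2-yl (3R)-3-hydroxy-2-methylidenehexanoate
Product: 4 1,1,1,3,3,3-hexafluoropropan-2-yl (3R)-2-methylidene-3-[(triisopropylsilyl)oxy]hexanoate
Conditions: TIPSOTf, 2,6-lutidine, CH2Cl2, −78 → 0 °C
Reagents that add atoms: triisopropylsilyl triflate, CC(C)[Si](C(C)C)(C(C)C)OS(=O)(=O)C(F)(F)F
Why: O-silylation with a silyl triflate and a hindered, non-nucleophilic pyridine protects the secondary alcohol with retention (only the O–H bond reacts) and leaves the activated ester alone, which imidazole-type conditions might not.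

**Step 3**
Reactants: 4 1,1,1,3,3,3-hexafluoropropan-2-yl (3R)-2-methylidene-3-[(triisopropylsilyl)oxy]hexanoate
Product: 5 tert-butyl (3R)-2-methylidene-3-[(triisopropylsilyl)oxy]hexanoate
Conditions: LiOtBu (1.05 equiv), THF, −78 → −20 °C
Reagents that add atoms: lithium tert-butoxide, [Li+].CC(C)(C)[O-]
Why: Alkoxide transesterification (acyl substitution) of an activated fluoroalkyl ester is fast at low temperature and is driven by release of the much less basic hexafluoroisopropoxide, while the cold, near-stoichiometric conditions should keep conjugate addition of the bulky alkoxide out of play.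

**Step 4**
Reactants: 5 tert-butyl (3R)-2-methylidene-3-[(triisopropylsilyl)oxy]hexanoate; 6 bromoform
Product: 7 tert-butyl 2,2-dibromo-1-{(1R)-1-[(triisopropylsilyl)oxy]butyl}cyclopropane-1-carboxylate (both epimers at ring C1)
Conditions: CHBr3 (excess), 50% aq NaOH, BnEt3NCl (5 mol %), CH2Cl2, 0 °C → rt, vigorous stirring
Reagents that add atoms: none
Why: Phase-transfer dibromocyclopropanation of 2-substituted acrylates is known and gives the same product by [2+1] carbene addition or by conjugate addition of tribromomethanide and 3-exo-tet closure; the tert-butyl ester and TIPS ether resist the hydroxide, silyloxide is too poor a leaving group for SN2′ loss, and the new ring centre needs no control because step 6 erases it.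

**Step 5**
Reactants: 7 tert-butyl 2,2-dibromo-1-{(1R)-1-[(triisopropylsilyl)oxy]butyl}cyclopropane-1-carboxylate
Product: 8 2,2-dibromo-1-{(1R)-1-[(triisopropylsilyl)oxy]butyl}cyclopropane-1-carboxylic acid (both epimers at ring C1)
Conditions: TFA/CH2Cl2 (1:4), 0 °C → rt
Reagents that add atoms: none
Why: Acidolysis of a tert-butyl ester (alkyl–oxygen cleavage, loss of isobutene) is indifferent to the crowding around the quaternary acyl carbon, and neither the gem-dibromocyclopropane nor the hindered secondary TIPS ether should react with anhydrous TFA at this temperature.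

**Step 6**
Reactants: 8 2,2-dibromo-1-{(1R)-1-[(triisopropylsilyl)oxy]butyl}cyclopropane-1-carboxylic acid
Product: 9 4-bromo-3-{(1R)-1-[(triisopropylsilyl)oxy]butyl}furan-2(5H)-one
Conditions: AgO2CCF3 (1.5 equiv), CF3CH2OH, 70 °C, dark
Reagents that add atoms: none
Why: Monovalent silver abstracts the bromide lying cis to the carboxyl while the σ bond opposite the CBr2 carbon opens in a disrotatory two-electron electrocyclic process, and because groups cis to the leaving group turn inward, the 2-bromoallyl cation forms with the carboxyl pointing at the CH2 terminus and the silyloxybutyl group pointing away. The carboxyl oxygen then binds that terminus (O1–C5), the C3=C4 double bond stays with bromine on C4, the proton goes to trifluoroacetate, and relief of ring strain together with precipitation of AgBr provides the driving force. The closest known reaction type is the silver- or heat-induced cyclopropyl-to-allyl cation opening of gem-dihalocyclopropanes with capture by a tethered oxygen nucleophile, which includes the conversion of 2,2-dihalocyclopropanecarboxylic acids into 4-halobutenolides. The furanone closes in a formal 5-endo-trig mode, acceptable here because the acceptor is a cation whose CH2 end is still twisting out of the former ring plane when the oxygen arrives. No stereocentre is created: the ring centre of 8 becomes sp2 C3, so both epimers converge on one product, and C1′ is a spectator under these non-basic conditions. The step needs torquoselectivity (carboxyl inward, not the side chain) and internal rather than solvent capture; the first is secured by the bulk of the CH(OTIPS)Pr group and by either bromide being free to leave, the second by the ionising but weakly nucleophilic solvent and the proximity of the carboxyl.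

**Step 7**
Reactants: 9 4-bromo-3-{(1R)-1-[(triisopropylsilyl)oxy]butyl}furan-2(5H)-one
Product: 10 4-bromo-2-[(tert-butyldimethylsilyl)oxy]-3-{(1R)-1-[(triisopropylsilyl)oxy]butyl}furan
Conditions: TBSOTf (1.2 equiv), Et3N (1.6 equiv), CH2Cl2, 0 °C; rapid basic work-up, used at once
Reagents that add atoms: tert-butyldimethylsilyl triflate, CC(C)(C)[Si](C)(C)OS(=O)(=O)C(F)(F)F
Why: Soft enolisation (O-silylation of the lactone carbonyl, then removal of the acidified C5–H by the amine) is routine for 4-halobutenolides and gives the aromatic 2-silyloxyfuran, from which the C1′ silyloxy group, unlike an acyloxy group, is too poor a leaving group to be pushed out.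

**Step 8**
Reactants: 10 4-bromo-2-[(tert-butyldimethylsilyl)oxy]-3-{(1R)-1-[(triisopropylsilyl)oxy]butyl}furan; 11 carbon tetrabromide
Product: 13 4-bromo-5-(dibromomethylidene)-3-{(1R)-1-[(triisopropylsilyl)oxy]butyl}furan-2(5H)-one, via tribromomethyl lactone 12 (not isolated)
Conditions: CBr4 (1.5 equiv), Et3B (0.2 equiv), air, CH2Cl2, 0 °C; then iPr2NEt (2.5 equiv), 0 °C
Reagents that add atoms: none
Why: Proposed new method: ethyl radicals from Et3B/O2 take bromine from CBr4, the electrophilic tribromomethyl radical adds to the unsubstituted and most electron-rich position C5 of the 2-silyloxyfuran to give an allyl radical whose spin at C2 is flanked by two oxygens, this strongly reducing radical carries the chain by bromine or electron transfer from CBr4, collapse at C2 expels TBSBr to leave lactone 12 (C5 epimers, irrelevant), and iPr2NEt then removes the acidic C5–H with E1cB loss of bromide from the CBr3 group (a far better leaving group than the C1′ silyloxide) to form C5=CBr2; the closest known reaction types are the Et3B- or light-initiated radical polyhaloalkylation of silyl enol ethers and ketene silyl acetals (Kharasch-type addition with loss of silyl halide, then HX loss to β,β-dihaloenones), not yet extended to the vinylogous position of a 2-silyloxyfuran.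

**Step 9**
Reactants: 13 4-bromo-5-(dibromomethylidene)-3-{(1R)-1-[(triisopropylsilyl)oxy]butyl}furan-2(5H)-one
Product: 14 4-bromo-5-(dibromomethylidene)-3-[(1R)-1-hydroxybutyl]furan-2(5H)-one
Conditions: 48% aq HF, MeCN, rt
Reagents that add atoms: none
Why: Acidic fluoride desilylation cleaves only the Si–O bond, so C1′ keeps its configuration, and it is preferred to basic fluoride because polyhalogenated ylidenebutenolides withstand strong acid but add nucleophiles and bases readily.

**Step 10**
Reactants: 14 4-bromo-5-(dibromomethylidene)-3-[(1R)-1-hydroxybutyl]furan-2(5H)-one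
Product: 15 (1R)-1-[4-bromo-5-(dibromomethylidene)-2-oxo-2,5-dihydrofuran-3-yl]butyl acetate
Conditions: Ac2O (1.5 equiv), Sc(OTf)3 (2 mol %), MeCN, 0 °C
Reagents that add atoms: acetic anhydride, CC(=O)OC(C)=O
Why: Lewis-acid-catalysed acylation of a hindered secondary alcohol forms the O–acyl bond without touching C1′–O (retention), avoids nucleophilic amine catalysts that could add to the bromodienone, and should not ionise C1′ because the adjacent ring is strongly electron-poor.

**Compound list**
1 | butanal | CCCC=O | starting material
2 | 1,1,1,3,3,3-hexafluoropropan-2-yl acrylate | C=CC(=O)OC(C(F)(F)F)C(F)(F)F | starting material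
3 | 1,1,1,3,3,3-hexafluoropropan-2-yl (3R)-3-hydroxy-2-methylidenehexanoate | CCC[C@@H](O)C(=C)C(=O)OC(C(F)(F)F)C(F)(F)F | intermediate
4 | 1,1,1,3,3,3-hexafluoropropan-2-yl (3R)-2-methylidene-3-[(triisopropylsilyl)oxy]hexanoate | CCC[C@@H](O[Si](C(C)C)(C(C)C)C(C)C)C(=C)C(=O)OC(C(F)(F)F)C(F)(F)F | intermediate
5 | tert-butyl (3R)-2-methylidene-3-[(triisopropylsilyl)oxy]hexanoate | CCC[C@@H](O[Si](C(C)C)(C(C)C)C(C)C)C(=C)C(=O)OC(C)(C)C | intermediate
6 | bromoform | BrC(Br)Br | starting material
7 | tert-butyl 2,2-dibromo-1-{(1R)-1-[(triisopropylsilyl)oxy]butyl}cyclopropane-1-carboxylate (both epimers at ring C1) | CCC[C@@H](O[Si](C(C)C)(C(C)C)C(C)C)C1(C(=O)OC(C)(C)C)CC1(Br)Br | intermediate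
8 | 2,2-dibromo-1-{(1R)-1-[(triisopropylsilyl)oxy]butyl}cyclopropane-1-carboxylic acid (both epimers at ring C1) | CCC[C@@H](O[Si](C(C)C)(C(C)C)C(C)C)C1(C(=O)O)CC1(Br)Br | intermediate
9 | 4-bromo-3-{(1R)-1-[(triisopropylsilyl)oxy]butyl}furan-2(5H)-one | CCC[C@@H](O[Si](C(C)C)(C(C)C)C(C)C)C1=C(Br)COC1=O | intermediate
10 | 4-bromo-2-[(tert-butyldimethylsilyl)oxy]-3-{(1R)-1-[(triisopropylsilyl)oxy]butyl}furan | CCC[C@@H](O[Si](C(C)C)(C(C)C)C(C)C)c1c(Br)coc1O[Si](C)(C)C(C)(C)C | intermediate
11 | carbon tetrabromide | BrC(Br)(Br)Br | starting material
12 | 4-bromo-5-(tribromomethyl)-3-{(1R)-1-[(triisopropylsilyl)oxy]butyl}furan-2(5H)-one (both C5 epimers, not isolated) | CCC[C@@H](O[Si](C(C)C)(C(C)C)C(C)C)C1=C(Br)C(C(Br)(Br)Br)OC1=O | intermediate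
13 | 4-bromo-5-(dibromomethylidene)-3-{(1R)-1-[(triisopropylsilyl)oxy]butyl}furan-2(5H)-one | CCC[C@@H](O[Si](C(C)C)(C(C)C)C(C)C)C1=C(Br)C(=C(Br)Br)OC1=O | intermediate
14 | 4-bromo-5-(dibromomethylidene)-3-[(1R)-1-hydroxybutyl]furan-2(5H)-one | CCC[C@@H](O)C1=C(Br)C(=C(Br)Br)OC1=O | intermediate
15 | (1R)-1-[4-bromo-5-(dibromomethylidene)-2-oxo-2,5-dihydrofuran-3-yl]butyl acetate | CCC[C@@H](OC(C)=O)C1=C(Br)C(=C(Br)Br)OC1=O | target

Total step count: 10. Longest linear sequence: 10 steps (1 and 2 to 15).

**Steps most likely to fail**

Step 8 (new method). Bromine transfer from CBr4 to C5 may outrun C–C bond formation, the radical chain may stall, or hydrogen may be abstracted at the furylic C1′–H. The fallback sets out from 10 and comes back at 13, and it builds C6 by ionic, known chemistry.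
- Vinylogous Mannich reaction of 10 with dimethyl(methylidene)ammonium iodide in CH2Cl2 should give the 5-(dimethylaminomethyl)butenolide F1.
- MeI turns F1 into the trimethylammonium iodide F2, and iPr2NEt induces Hofmann-type elimination to the 5-methylidenebutenolide F3.
- Br2 in CH2Cl2 adds across the exocyclic alkene to give the 5-bromo-5-(bromomethyl)lactone F4, and iPr2NEt removes HBr to give the (Z)-5-(bromomethylidene)butenolide F5.
- A second Br2 addition gives the 5-bromo-5-(dibromomethyl)lactone F6, and a second dehydrobromination delivers 13.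

Step 6. The allyl cation may be intercepted by solvent or trifluoroacetate before the in-plane carboxyl oxygen reaches the CH2 terminus. The ionisation is also slowed by the electron-withdrawing carboxyl, and the acid released may cause loss of the silyl group. The fallback sets out from 7 and comes back at 9, and it separates ionisation from ring closure.
- The tert-butyl ester 7 is opened with AgNO3 and CaCO3 in aqueous acetone, so that water is the deliberate nucleophile at the CH2 terminus. This should give the (E)-3-bromo-4-hydroxybut-2-enoate F7, with CH2OH cis to the ester.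
- TFA in CH2Cl2 then removes the tert-butyl group, and the hydroxy acid lactonises by 5-exo-trig acyl substitution to 9.

Step 4. Addition to the hindered, electron-poor alkene may be too slow to compete with hydrolysis of the carbene, and silyloxide may undergo β-elimination from the enolate formed by conjugate addition of tribromomethanide. The fallback sets out from 5 and comes back at 8, and it changes the oxidation level so that the alkene is electron-rich.
- iBu2AlH in CH2Cl2 at −78 °C reduces 5 to the allylic alcohol F8.
- Phase-transfer addition of dibromocarbene (CHBr3, 50% aq NaOH, BnEt3NCl), well known for substituted allylic alcohols, gives the dibromocyclopropylmethanol F9.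
- Dess–Martin oxidation gives the cyclopropanecarbaldehyde F10, and Pinnick oxidation (NaClO2, NaH2PO4, 2-methylbut-2-ene) gives acid 8.

**Further compounds**
F1 | step 8 | 4-bromo-5-[(dimethylamino)methyl]-3-{(1R)-1-[(triisopropylsilyl)oxy]butyl}furan-2(5H)-one (both C5 epimers) | CCC[C@@H](O[Si](C(C)C)(C(C)C)C(C)C)C1=C(Br)C(CN(C)C)OC1=O
F2 | step 8 | (3-bromo-5-oxo-4-{(1R)-1-[(triisopropylsilyl)oxy]butyl}-2,5-dihydrofuran-2-yl)-N,N,N-trimethylmethanaminium iodide | CCC[C@@H](O[Si](C(C)C)(C(C)C)C(C)C)C1=C(Br)C(C[N+](C)(C)C)OC1=O.[I-]
F3 | step 8 | 4-bromo-5-methylidene-3-{(1R)-1-[(triisopropylsilyl)oxy]butyl}furan-2(5H)-one | CCC[C@@H](O[Si](C(C)C)(C(C)C)C(C)C)C1=C(Br)C(=C)OC1=O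
F4 | step 8 | 4,5-dibromo-5-(bromomethyl)-3-{(1R)-1-[(triisopropylsilyl)oxy]butyl}furan-2(5H)-one (both C5 epimers) | CCC[C@@H](O[Si](C(C)C)(C(C)C)C(C)C)C1=C(Br)C(Br)(CBr)OC1=O
F5 | step 8 | (5Z)-4-bromo-5-(bromomethylidene)-3-{(1R)-1-[(triisopropylsilyl)oxy]butyl}furan-2(5H)-one | CCC[C@@H](O[Si](C(C)C)(C(C)C)C(C)C)C1=C(Br)/C(=C/Br)OC1=O
F6 | step 8 | 4,5-dibromo-5-(dibromomethyl)-3-{(1R)-1-[(triisopropylsilyl)oxy]butyl}furan-2(5H)-one (both C5 epimers) | CCC[C@@H](O[Si](C(C)C)(C(C)C)C(C)C)C1=C(Br)C(Br)(C(Br)Br)OC1=O
F7 | step 6 | tert-butyl (2E)-3-bromo-4-hydroxy-2-{(1R)-1-[(triisopropylsilyl)oxy]butyl}but-2-enoate | CCC[C@@H](O[Si](C(C)C)(C(C)C)C(C)C)/C(C(=O)OC(C)(C)C)=C(\Br)CO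
F8 | step 4 | (3R)-2-methylidene-3-[(triisopropylsilyl)oxy]hexan-1-ol | CCC[C@@H](O[Si](C(C)C)(C(C)C)C(C)C)C(=C)CO
F9 | step 4 | (2,2-dibromo-1-{(1R)-1-[(triisopropylsilyl)oxy]butyl}cyclopropyl)methanol (both epimers at ring C1) | CCC[C@@H](O[Si](C(C)C)(C(C)C)C(C)C)C1(CO)CC1(Br)Br
F10 | step 4 | 2,2-dibromo-1-{(1R)-1-[(triisopropylsilyl)oxy]butyl}cyclopropane-1-carbaldehyde (both epimers at ring C1) | CCC[C@@H](O[Si](C(C)C)(C(C)C)C(C)C)C1(C=O)CC1(Br)Br
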